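**Assumption:** natural (2S)-(−)-pinostrobin (CAS 480-37-5, fingerroot isolate) is bought in gram quantity; its ee is checked by chiral HPLC and upgraded by recrystallisation if needed.

## Retrosynthetic overview

1. The only stereocentre (C2, S) and the whole flavanone skeleton are bought as (2S)-pinostrobin (1). The C10 chain, with its 2E alkene already in place, is bought as geraniol (2).
2. Key disconnection: the C6–C1″ bond of the target (4) goes back to the 5-O-geranyl ether (3) by an O→C [1,3] allyl shift. The migrating group lands on C6, the only free carbon ortho to O5.
3. Second disconnection: the C5–O–C1″ ether of 3 goes back to 1 + 2 (Mitsunobu, base-free so C2 cannot racemise through the chalcone).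
4. Ring order: no ring is formed in the route; rings A, B and C all arrive intact in 1.

## Route

**Step 1**

- Reactants: 1, (2S)-pinostrobin [(2S)-5-hydroxy-7-methoxy-2-phenylchroman-4-one]; 2, geraniol [(2E)-3,7-dimethylocta-2,6-dien-1-ol].
- Product: 3, (2S)-5-[(2E)-3,7-dimethylocta-2,6-dienyloxy]-7-methoxy-2-phenylchroman-4-one (5-O-geranylpinostrobin).
- Conditions: geraniol (1.3 equiv), PPh3 (1.5 equiv), DIAD (1.5 equiv), THF, 0 °C → rt, 12 h; chromatography on Et3N-deactivated silica.
- Reagents that add atoms: geraniol (2), OC/C=C(\C)CCC=C(C)C, supplies the C10H17 group. PPh3 and DIAD leave no atoms.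
- Why: Mitsunobu etherification, in which the chelated 5-OH is still acidic enough to protonate the betaine and then displaces the primary allylic oxyphosphonium by SN2 at C1″, so the 2E alkene is untouched; with no base present the flavanone cannot open to the achiral chalcone, so C2 stays S.

**Step 2**

- Reactants: 3, 5-O-geranylpinostrobin.
- Product: 4, (2S)-6-geranylpinostrobin [(2S)-6-[(2E)-3,7-dimethylocta-2,6-dienyl]-5-hydroxy-7-methoxy-2-phenylchroman-4-one].
- Conditions: montmorillonite K10 (oven-dried, about 2 wt equiv), CH2Cl2, 0 °C → rt, 2–4 h; filter, chromatograph. Recovered 1 is recycled.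
- Reagents that add atoms: none (isomerisation).
- Why: clay-promoted formal [1,3]-sigmatropic O→C allyl shift of an aryl allyl ether, which proceeds through a surface-bound tight aryloxide/geranyl-cation pair and not a concerted pericyclic path; the pair collapses at the adjacent free ortho carbon C6 through the primary terminus C1″, so the geranyl group arrives un-inverted with its 2″E alkene intact and C2 is not touched. A thermal or Eu(III) [3,3] Claisen was rejected because it gives the 6-(reverse-geranyl) product or, after Cope, the 8-geranyl isomer as an E/Z mixture.

Expected by-products in step 2 are the 8-C-geranyl isomer, de-geranylated 1, and traces of chroman from acid cyclisation. The target is identified by the chelated 5-OH (about δ 12), a one-proton H-8 singlet, and HMBC from the benzylic CH2 to both C5 and C7.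

## Compound list

1 | (2S)-pinostrobin, (2S)-5-hydroxy-7-methoxy-2-phenylchroman-4-one | COc1cc2c(c(O)c1)C(=O)C[C@@H](c1ccccc1)O2 | starting material

2 | geraniol, (2E)-3,7-dimethylocta-2,6-dien-1-ol | OC/C=C(\C)CCC=C(C)C | starting material

3 | (2S)-5-O-geranylpinostrobin | COc1cc2c(c(OC/C=C(\C)CCC=C(C)C)c1)C(=O)C[C@@H](c1ccccc1)O2 | intermediate

4 | (2S)-6-geranylpinostrobin | COc1cc2c(c(O)c1C/C=C(\C)CCC=C(C)C)C(=O)C[C@@H](c1ccccc1)O2 | target

## Summary

Total step count: 2. Longest linear sequence: 2.

Steps most likely to fail (the route has only two steps, so both are ranked and the third entry is the remaining point of failure):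

1. **Step 2 (O→C shift).** Risks are C8 versus C6 delivery, simple ether cleavage back to 1, and acid-induced cyclisation of the geranyl chain. Fallback: abandon the ether route and make the C6–C bond by cross-coupling. Iodinate 1 at C6 under 5-OH direction (BnMe3N·ICl2, CaCO3, CH2Cl2/MeOH), then Stille-couple with (E)-geranyltributylstannane (Pd(PPh3)4, DMF), which is expected to couple at the primary terminus with the E alkene retained.
2. **Step 1 (Mitsunobu on the chelated, hindered 5-OH).** Risks are slow conversion, SN2′ (linalyl) ether, and alkylation of the hydrazide by-product. Fallback: base-free Pd(0) Tsuji–Trost O-allylation of 1 with geranyl methyl carbonate (Pd(PPh3)4, THF, rt), which uses a π-allyl electrophile in place of the oxyphosphonium.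
3. **Stereochemical quality of purchased 1.** 5-Hydroxyflavanones can be partly racemic after isolation, and C2 is never corrected later. Fallback: change the chiral source to (2S)-pinocembrin (propolis isolate) and methylate the 7-OH selectively under neutral Mitsunobu conditions (MeOH, PPh3, DIAD), which adds one step.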